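# Proposed synthesis of 5,7-dihydroxy-6-methoxy-3-(2,3,4-trimethoxyphenyl)-4H-chromen-4-one (16)

## Structural features

The target is an isoflavone: benzene ring A is fused to the 4-pyranone ring C, and the 2,3,4-trimethoxyphenyl ring B hangs from C3 through the single C3–C1' bond. Ring A carries the contiguous set 5-OH, 6-OMe, 7-OH beside an unsubstituted C8, so O1, O5 and O7 form a phloroglucinol pattern with a fourth oxygen inserted at C6. The target has no stereocentre; the only stereocentres met on the way are the two adjacent oxirane carbons of 11, and both disappear in the key step. The fragile points are the two free phenols on a very electron-rich ring A, the flanked methoxy groups at C6 and C3' (the ones a strong Lewis acid removes first), and the C2=C3 enol-ether bond of ring C, which hot alkali opens and hydrogen can saturate. The real difficulty is regiochemical: ring C must close through the ring A oxygen next to the unsubstituted carbon, since closure through the other ortho oxygen would give the 8-methoxy isomer, and two of the six oxygens must end as hydroxyls while four stay methylated. The key step exploits the fact that C3 carries both ring B and the C4 carbonyl: the carbon bonded to C1' is benzylic to a ring with methoxy groups ortho and para, so in an oxirane it ionises readily and takes over the ring A aroyl group from the neighbouring carbon, which is left as the C2 aldehyde.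

## Logic of the disconnections

16 to 15. The two O–CH2Ph bonds at O5 and O7 are cut last. Benzyl ethers tolerate alkali, alkaline peroxide, BF3 at low temperature and zerovalent palladium, and they leave by neutral hydrogenolysis that touches none of the four methyl ethers, so both phenols stay masked through the whole route. The forward step must stop before the C2=C3 bond is reduced.

15 to 12. The O1–C2 bond of ring C is cut and the freed oxygen is capped as an allyl ether. In 12 the C2 carbon is already at the aldehyde oxidation level, so ring closure needs only a free phenol and loss of water. Because the other two ring A oxygens are benzylated, only the allylated one can close, which fixes the 6-methoxy pattern. The forward step needs an allyl acceptor that is neither basic nor an amine, since an amine could condense with or cleave the formyl group.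

12 to 11 (strategic cut). The C3–C4 bond is cut, the carbonyl carbon is returned to the carbon that becomes C2, and the oxygen is tied back as an oxirane. This turns the branched 1,2-diaryl skeleton into the linear 1,3-diaryl skeleton of an aldol product. The forward step demands ionisation at the benzylic oxirane carbon only, migration of the aroyl group in preference to hydride, and survival of benzyl, allyl and methyl ethers under a Lewis acid.

11 to 10. Both C–O bonds of the oxirane are removed, leaving an enone. The forward reagent must be a nucleophilic oxidant, because an electrophilic one would attack the allyl double bond and the electron-rich rings.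

10 to 8 and 9. The Cα=Cβ double bond is cut. This makes the route convergent and brings in ring B complete with its three methoxy groups as 9. The forward step needs a methyl ketone whose ortho oxygens are both etherified and protecting groups that tolerate hydroxide.

8 to 6 and 7. The O–allyl bond is cut. The forward step must alkylate a chelated phenol without heating to the point of a Claisen rearrangement.

6 to 5. The O–CH3 bond at the oxygen that becomes the 6-methoxy group is cut. This leaves a hydroquinone whose two hydroxyls differ sharply, one being chelated to the acetyl group and the other not. The forward step must stop at the monomethyl ether.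

5 to 3. The C–O bond at the ring carbon between the two benzyloxy groups is cut. That carbon is para to the only free phenol, the position a persulfate oxidation attacks, so the fourth oxygen is placed without ambiguity. Directed C–H borylation of a benzylated ring was set aside because it would have to pick one core C–H bond out of many unhindered ones on the benzyl groups, and a Lewis-acid acetylation beside benzyl ethers was set aside because it invites loss of the ortho benzyl group. The price of the chosen cut is a forward step of modest conversion on cheap material.

3 to 1 and 2. Two O–benzyl bonds are cut, back to 1, which already carries the acetyl group and all three ring oxygens, and two equivalents of 2. The forward step relies on the hydrogen bond that shields the last ortho hydroxyl, and that hydroxyl is the future O1.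

## Other disconnections considered

Alternative 1: Ring B is built and not bought. The cut runs through C5'–C6' and C1'–C2'. The pieces are 4-chloro-2,3-dimethoxycyclobut-2-en-1-one A3 (racemic) and a finished chromone that already carries a two-carbon vinyl unit at C3, 5,7-bis(benzyloxy)-6-methoxy-3-[(E)-2-(tributylstannyl)ethenyl]chromen-4-one A2.
- Forward key step: Pd2(dba)3 with tri(2-furyl)phosphine would join the chloride-bearing carbon of A3 to the stannylated carbon of A2 (Stille coupling, C5'–C6'). Thermal four-electron ring opening to a dienylketene, six-electron ring closure (C1'–C2') and tautomerisation would then give the phenol 5,7-bis(benzyloxy)-3-(2-hydroxy-3,4-dimethoxyphenyl)-6-methoxychromen-4-one A1.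
- In favour: the conditions are neutral, with no Lewis acid near the benzyl ethers. Every ring B oxygen is placed unambiguously. Ring C is already in place, so no temporary group on O1 is needed; on that point it is better than the chosen plan.
- Against: the ring it builds is available complete as 9. A1 still lacks the 2'-methyl group, so an extra O-methylation precedes hydrogenolysis. A2 would need ring C closure, C3 halogenation and stannylvinylation starting from 6, and A3 needs its own sequence. Tin is used stoichiometrically.
- Comparison: on ring A regiochemistry the two plans are equal, since both rest on the single free phenol of 6. On mechanism both use well-precedented reaction types. On step economy the alternative is clearly worse, with a main line at least as long plus a second branch.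

Alternative 2: A 2,3-aryl shift on a flavanone. The cut is the C3–C1' bond, with ring B reconnected to C2. This leads back to 5,7-bis(benzyloxy)-6-methoxy-2-(2,3,4-trimethoxyphenyl)chroman-4-one A5 (racemic).
- Forward key step: PhI(OH)OTs, a trivalent iodine electrophile, would attack the enol of A5 at C3. As iodobenzene leaves, ring B bridges and migrates from C2 to C3, and loss of the C3 proton leaves the C2=C3 bond. The product is 5,7-bis(benzyloxy)-6-methoxy-3-(2,3,4-trimethoxyphenyl)chromen-4-one A4, which is the same compound as 15.
- In favour: A5 should be available from 6 and 9 by Claisen–Schmidt condensation with oxa-Michael closure. Allylation, epoxidation and deallylation all fall away, and A4 would be reached about three steps sooner. Ring B, with donors ortho and para, is an ideal migrating group.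
- Against: the C3-iodanyl intermediate can partition in several ways: loss of the C2 hydrogen without migration, capture by solvent at C3, or ring contraction. Migration needs ring B antiperiplanar to the leaving group. The oxidant is an electrophile and must spare C8–H of the very electron-rich ring A, the benzyl ethers and ring B.
- Comparison: on structure the plans are equal, with the same phenol fixing O1. On step economy the alternative is the better. On mechanism the chosen plan is a redox-neutral isomerisation whose selectivity (acyl against hydride) is inherent, whereas here the outcome depends on how an oxidised intermediate partitions in the presence of oxidisable rings.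

Alternative 3: Aldehyde C–H annulation with a silyl alkyne. The cut takes both bonds that tie ring C together, C4–C3 and O1–C2. The pieces are 4,6-bis(benzyloxy)-2-hydroxy-5-methoxybenzaldehyde A7 and trimethyl[(2,3,4-trimethoxyphenyl)ethynyl]silane A8.
- Forward key step: [RhCl2(C5Me5)]2 activated by AgSbF6 would, directed by the phenoxide, cleave the formyl C–H bond of A7 to an acyl complex of trivalent rhodium. A8 inserts with the acyl carbon on the aryl-bearing alkyne carbon (C4–C3) and rhodium on the silyl-bearing one. C–O reductive elimination (O1–C2) closes ring C, and Cu(OAc)2 returns monovalent rhodium to the trivalent state. The product is 5,7-bis(benzyloxy)-6-methoxy-3-(2,3,4-trimethoxyphenyl)-2-(trimethylsilyl)chromen-4-one A6, which needs protodesilylation at C2 before hydrogenolysis.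
- In favour: it is the most convergent plan. Ring C and the C3–aryl bond arise in one step, no group is needed on O1, and A8 is one coupling step from an aryl halide. On step economy it is equal or better.
- Against: aryl alkynes tend to place the aryl group next to oxygen, and the silyl group is relied on to reverse this. A slip in insertion sense would put ring B on C2, an error the aldol-derived skeleton of the chosen plan cannot make. Silyl alkynes can lose silicon in the presence of AgSbF6 and Cu(OAc)2. The formyl group of A7 is flanked by two ortho oxygens, which slows C–H cleavage and invites decarbonylation. A7 requires the ring A oxygenation problem to be solved again in the aldehyde series.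
- Comparison: on ring A regiochemistry the plans are equal. On step economy the alternative is equal or better. On security of the C2/C3 connectivity the chosen plan is the better.

Key step: step 7

Assumption: compound 1 is used as its commercial monohydrate, the water being covered by the slight excess of K2CO3. Epoxide 11 is racemic and trans, one enantiomer is drawn, and both enantiomers lead to the same achiral 12.

## Route

Step 1
Reactants: 1 1-(2,4,6-trihydroxyphenyl)ethanone; 2 benzyl bromide (two equivalents are incorporated)
Product: 3 1-[2,4-bis(benzyloxy)-6-hydroxyphenyl]ethanone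
Conditions: BnBr (2.05 equiv), K2CO3 (2.2 equiv), DMF, 0 °C to rt
Reagents that add atoms: benzyl bromide (the second equivalent of 2), BrCc1ccccc1
Why: Twofold Williamson etherification; the 4-hydroxyl (para to the acetyl, most acidic, not chelated) and one of the two equivalent ortho hydroxyls are alkylated, after which the last hydroxyl is held in a six-membered hydrogen bond to the acetyl carbonyl and resists the limited amount of halide at room temperature. That surviving oxygen is the one that becomes O1.

Step 2
Reactants: 3 1-[2,4-bis(benzyloxy)-6-hydroxyphenyl]ethanone
Product: 5 1-[2,4-bis(benzyloxy)-3,6-dihydroxyphenyl]ethanone, via potassium aryl sulfate 4 (not isolated)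
Conditions: K2S2O8 (1.1 equiv), aq NaOH, pyridine, 15 °C; then aq HCl, 85 °C, N2
Reagents that add atoms: potassium peroxodisulfate, [K+].[K+].[O-]S(=O)(=O)OOS(=O)(=O)[O-]
Why: Elbs persulfate oxidation: the phenoxide of 3 attacks a peroxide oxygen through its para carbon, the ring carbon between the two benzyloxy groups, to give the aryl sulfate 4, which hot dilute acid hydrolyses at the S–O bond; unchanged 3 is extracted for recycling before the hydrolysis. Para attack is the normal course of this reaction when the para position is free, so the new oxygen is placed unambiguously.

Step 3
Reactants: 5 1-[2,4-bis(benzyloxy)-3,6-dihydroxyphenyl]ethanone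
Product: 6 1-[2,4-bis(benzyloxy)-6-hydroxy-3-methoxyphenyl]ethanone
Conditions: MeI (1.05 equiv), K2CO3 (1.1 equiv), acetone, 40 °C, N2
Reagents that add atoms: iodomethane, CI
Why: Williamson etherification, selective because the 6-hydroxyl is chelated to the acetyl carbonyl and far less nucleophilic than the free 3-hydroxyl; a slight excess of MeI under N2 (5 is an air-sensitive hydroquinone) should stop at the monoether.

Step 4
Reactants: 6 1-[2,4-bis(benzyloxy)-6-hydroxy-3-methoxyphenyl]ethanone; 7 allyl bromide
Product: 8 1-[6-(allyloxy)-2,4-bis(benzyloxy)-3-methoxyphenyl]ethanone
Conditions: allyl bromide (1.5 equiv), K2CO3, DMF, 60 °C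
Reagents that add atoms: none
Why: Williamson etherification of the chelated phenol, which needs the dipolar solvent and gentle heating; 60 °C is far below the temperature of an aromatic Claisen rearrangement. The allyl group marks the future O1 and is orthogonal to benzyl.

Step 5
Reactants: 8 1-[6-(allyloxy)-2,4-bis(benzyloxy)-3-methoxyphenyl]ethanone; 9 2,3,4-trimethoxybenzaldehyde
Product: 10 (E)-1-[6-(allyloxy)-2,4-bis(benzyloxy)-3-methoxyphenyl]-3-(2,3,4-trimethoxyphenyl)prop-2-en-1-one
Conditions: KOH, EtOH/H2O, rt
Reagents that add atoms: none
Why: Claisen–Schmidt (crossed aldol) condensation: the methyl ketone is the only enolisable partner and 9 cannot enolise; E1cB loss of water gives the conjugated E alkene as the thermodynamic isomer. Allyl and benzyl ethers are inert to KOH at room temperature.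

Step 6
Reactants: 10 (E)-1-[6-(allyloxy)-2,4-bis(benzyloxy)-3-methoxyphenyl]-3-(2,3,4-trimethoxyphenyl)prop-2-en-1-one
Product: 11 rac-[6-(allyloxy)-2,4-bis(benzyloxy)-3-methoxyphenyl][(2S,3R)-3-(2,3,4-trimethoxyphenyl)oxiran-2-yl]methanone (trans)
Conditions: 30% H2O2, aq NaOH, MeOH/THF, 0 °C to rt
Reagents that add atoms: hydrogen peroxide, OO
Why: Weitz–Scheffer epoxidation: hydroperoxide anion adds to the beta carbon and the enolate then displaces hydroxide from the O–O bond; because the addition is stepwise, the ring closes from the rotamer with aryl and aroyl anti, so the two new adjacent stereocentres are set trans to each other (racemic). The nucleophilic oxidant leaves the allyl double bond and the electron-rich rings alone, which a peracid would not.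

Step 7
Reactants: 11 rac-[6-(allyloxy)-2,4-bis(benzyloxy)-3-methoxyphenyl][(2S,3R)-3-(2,3,4-trimethoxyphenyl)oxiran-2-yl]methanone (trans)
Product: 12 (Z)-1-[6-(allyloxy)-2,4-bis(benzyloxy)-3-methoxyphenyl]-3-hydroxy-2-(2,3,4-trimethoxyphenyl)prop-2-en-1-one
Conditions: BF3·OEt2 (0.5 equiv), CH2Cl2, −20 to 0 °C; aq NaHCO3
Reagents that add atoms: none
Why: BF3 coordinates the oxirane oxygen and the C–O bond at the benzylic carbon ionises, because that carbon is bonded to C1' of ring B and the 2'- and 4'-methoxy groups delocalise the charge, whereas the other oxirane carbon is alpha to the ketone and cannot carry it. The ring A aroyl group then shifts with its bonding electrons from the alpha carbon to the cationic centre while the oxygen closes to a C=O; this forms the C3–C4 bond and turns the former alpha carbon into the C2 aldehyde, which rests as the hydrogen-bonded Z enol 12. The closest known reaction type is the Meinwald (semipinacol) rearrangement of alpha,beta-epoxy ketones with 1,2-acyl migration, long used on 2'-O-protected chalcone epoxides to reach alpha-formyl deoxybenzoins. No ring is closed and no stereocentre is created: both oxirane stereocentres are destroyed, so the racemic nature of 11 is irrelevant, and the enol geometry is fixed by the O–H···O=C hydrogen bond. Two selectivities are needed: ionisation at the benzylic carbon, secured by the donor pattern of ring B, and aroyl migration in preference to hydride (which would give a 1,2-diketone), secured by the intrinsic preference of acyl groups to migrate in these epoxy ketones. Both ortho oxygens of ring A are etherified, so neither can add to the cation and close a ring, and a substoichiometric Lewis acid at or below 0 °C for minutes should leave benzyl, allyl and methyl ethers intact.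

Step 8
Reactants: 12 (Z)-1-[6-(allyloxy)-2,4-bis(benzyloxy)-3-methoxyphenyl]-3-hydroxy-2-(2,3,4-trimethoxyphenyl)prop-2-en-1-one
Product: 15 5,7-bis(benzyloxy)-6-methoxy-3-(2,3,4-trimethoxyphenyl)-4H-chromen-4-one, via free phenol 13 (not isolated), via 2-hydroxyisoflavanone 14 (not isolated)
Conditions: Pd(PPh3)4 (5 mol %), TolSO2Na (1.5 equiv), THF/MeOH, rt; then HCl, MeOH, 40 °C
Reagents that add atoms: none
Why: Tsuji–Trost-type deallylation: zerovalent palladium ionises the aryl allyl ether to a pi-allyl complex that the soft, non-basic sulfinate traps as a sulfone, so no amine is present that could condense with or cleave the formyl group. The freed phenol 13 adds to the aldehyde carbon (6-exo-trig hemiacetal formation, O1–C2) to give 14, and acid-catalysed dehydration gives the aromatic pyranone; only this one oxygen is free, so the 8-methoxy isomer cannot arise.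

Step 9
Reactants: 15 5,7-bis(benzyloxy)-6-methoxy-3-(2,3,4-trimethoxyphenyl)-4H-chromen-4-one
Product: 16 5,7-dihydroxy-6-methoxy-3-(2,3,4-trimethoxyphenyl)-4H-chromen-4-one
Conditions: H2 (1 atm), 10% Pd/C, EtOAc/MeOH, rt
Reagents that add atoms: none
Why: Catalytic hydrogenolysis of the two benzylic C–O bonds; aryl methyl ethers are inert and the C2=C3 bond, a trisubstituted vinylogous ester double bond, is reduced far more slowly, so the reaction is stopped after uptake of two equivalents of H2.

## Compound list

1 | 1-(2,4,6-trihydroxyphenyl)ethanone | CC(=O)c1c(O)cc(O)cc1O | starting material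
2 | benzyl bromide | BrCc1ccccc1 | starting material
3 | 1-[2,4-bis(benzyloxy)-6-hydroxyphenyl]ethanone | CC(=O)c1c(O)cc(OCc2ccccc2)cc1OCc1ccccc1 | intermediate
4 | potassium 3-acetyl-2,6-bis(benzyloxy)-4-hydroxyphenyl sulfate (formed in the flask, not isolated) | CC(=O)c1c(O)cc(OCc2ccccc2)c(OS(=O)(=O)[O-])c1OCc1ccccc1.[K+] | intermediate
5 | 1-[2,4-bis(benzyloxy)-3,6-dihydroxyphenyl]ethanone | CC(=O)c1c(O)cc(OCc2ccccc2)c(O)c1OCc1ccccc1 | intermediate
6 | 1-[2,4-bis(benzyloxy)-6-hydroxy-3-methoxyphenyl]ethanone | CC(=O)c1c(O)cc(OCc2ccccc2)c(OC)c1OCc1ccccc1 | intermediate
7 | allyl bromide | C=CCBr | starting material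
8 | 1-[6-(allyloxy)-2,4-bis(benzyloxy)-3-methoxyphenyl]ethanone | CC(=O)c1c(OCC=C)cc(OCc2ccccc2)c(OC)c1OCc1ccccc1 | intermediate
9 | 2,3,4-trimethoxybenzaldehyde | COc1ccc(C=O)c(OC)c1OC | starting material
10 | (E)-1-[6-(allyloxy)-2,4-bis(benzyloxy)-3-methoxyphenyl]-3-(2,3,4-trimethoxyphenyl)prop-2-en-1-one | C=CCOc1cc(OCc2ccccc2)c(OC)c(OCc2ccccc2)c1C(=O)/C=C/c1ccc(OC)c(OC)c1OC | intermediate
11 | rac-[6-(allyloxy)-2,4-bis(benzyloxy)-3-methoxyphenyl][(2S,3R)-3-(2,3,4-trimethoxyphenyl)oxiran-2-yl]methanone (trans; racemic, one enantiomer drawn) | C=CCOc1cc(OCc2ccccc2)c(OC)c(OCc2ccccc2)c1C(=O)[C@H]1O[C@@H]1c1ccc(OC)c(OC)c1OC | intermediate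
12 | (Z)-1-[6-(allyloxy)-2,4-bis(benzyloxy)-3-methoxyphenyl]-3-hydroxy-2-(2,3,4-trimethoxyphenyl)prop-2-en-1-one | C=CCOc1cc(OCc2ccccc2)c(OC)c(OCc2ccccc2)c1C(=O)/C(=C\O)c1ccc(OC)c(OC)c1OC | intermediate
13 | (Z)-1-[2,4-bis(benzyloxy)-6-hydroxy-3-methoxyphenyl]-3-hydroxy-2-(2,3,4-trimethoxyphenyl)prop-2-en-1-one (formed in the flask, not isolated) | Oc1cc(OCc2ccccc2)c(OC)c(OCc2ccccc2)c1C(=O)/C(=C\O)c1ccc(OC)c(OC)c1OC | intermediate
14 | 5,7-bis(benzyloxy)-2-hydroxy-6-methoxy-3-(2,3,4-trimethoxyphenyl)chroman-4-one (formed in the flask, not isolated; mixture of C2/C3 diastereomers, configuration not controlled and lost on dehydration) | COc1ccc(C2C(O)Oc3cc(OCc4ccccc4)c(OC)c(OCc4ccccc4)c3C2=O)c(OC)c1OC | intermediate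
15 | 5,7-bis(benzyloxy)-6-methoxy-3-(2,3,4-trimethoxyphenyl)-4H-chromen-4-one | COc1ccc(-c2coc3cc(OCc4ccccc4)c(OC)c(OCc4ccccc4)c3c2=O)c(OC)c1OC | intermediate
16 | 5,7-dihydroxy-6-methoxy-3-(2,3,4-trimethoxyphenyl)-4H-chromen-4-one (no stereocentre) | COc1ccc(-c2coc3cc(O)c(OC)c(O)c3c2=O)c(OC)c1OC | target

## Step count, longest sequence and least certain steps

Total: 9 steps. Longest linear sequence: 9 steps (1, 3, 5, 6, 8, 10, 11, 12, 15, 16); compounds 2, 7 and 9 are purchased and enter directly.

**Step 7 (key step).**
- What may go wrong: Lewis-acid-induced loss of the benzyl group ortho to the ketone, with the liberated oxygen then closing onto the benzylic cation; hydride migration in competition with aroyl migration; Lewis-acid-accelerated allyl migration to C5 of ring A; or deformylation on prolonged contact. All stem from the fact that the cation is long-lived and several ether oxygens compete for BF3.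
- Fallback: it sets out from 10 and comes back at 15. Treating 10 with PhI(OH)OTs in MeOH at rt should add the trivalent iodine electrophile and methanol across the enone. Ring B then migrates from the beta to the alpha carbon as iodobenzene leaves (oxidative 1,2-aryl shift, the complementary migration to the same 1,2-diaryl skeleton). Capture by methanol should give 1-[6-(allyloxy)-2,4-bis(benzyloxy)-3-methoxyphenyl]-3,3-dimethoxy-2-(2,3,4-trimethoxyphenyl)propan-1-one F1 (racemic). The isolated allyl double bond is expected to react more slowly than the aryl-activated enone. Deallylation with Pd(PPh3)4 and TolSO2Na, which here meets no acidic enol, would give 1-[2,4-bis(benzyloxy)-6-hydroxy-3-methoxyphenyl]-3,3-dimethoxy-2-(2,3,4-trimethoxyphenyl)propan-1-one F2 (racemic). HCl in MeOH should then close ring C with loss of methanol to give 15.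

**Step 1.**
- What may go wrong: incomplete discrimination between the second and the third O-alkylation, leaving mono- and tribenzyl ethers beside 3, together with some C-benzylation of the ambident phloroglucinol-type phenoxide.
- Fallback: it sets out from 1 and comes back at 3. Exhaustive O-benzylation with 2 (3.5 equiv) and K2CO3 in DMF at 60 °C should give the single ether 1-[2,4,6-tris(benzyloxy)phenyl]ethanone F3. MgBr2·OEt2 in toluene/Et2O at reflux should then remove one benzyl group only: magnesium chelated between the ketone oxygen and an ortho ether oxygen delivers bromide to that benzylic carbon, and the resulting magnesium phenoxide chelate protects the second ortho ether. Selectivity between alkylation stages is thereby replaced by a chelation-controlled cleavage.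

**Step 2.**
- What may go wrong: low conversion and unproductive consumption of the oxidant, because the phenoxide of a dibenzyl ether dissolves poorly in aqueous alkali and the electron-rich ring is open to radical over-oxidation.
- Fallback: it sets out from 3 and comes back at 6. Oxidative dearomatisation of 3 with PhI(OAc)2 (2.2 equiv) in MeOH at 0 °C should place methanol twice at the para carbon and give 2-acetyl-3,5-bis(benzyloxy)-4,4-dimethoxycyclohexa-2,5-dien-1-one F4. Zn dust in AcOH should then re-aromatise it reductively, with loss of one methanol, directly to 6.

**Step 8.**
- What may go wrong: transfer of the allyl group from oxygen to the alpha carbon, because the enolate of the formyl ketone is itself a good soft nucleophile for the pi-allyl palladium intermediate; or loss of the formyl group to adventitious nucleophiles.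
- Fallback: it sets out from 12 and comes back at 15. [Ir(cod)(PMePh2)2]PF6 (a cationic complex of monovalent iridium, activated with H2) in THF at rt should isomerise the allyl ether to the enol ether (Z)-1-[2,4-bis(benzyloxy)-3-methoxy-6-[(E)-prop-1-en-1-yloxy]phenyl]-3-hydroxy-2-(2,3,4-trimethoxyphenyl)prop-2-en-1-one F5 without forming any allyl electrophile. Dilute HCl in THF/MeOH should then hydrolyse the enol ether, releasing propanal, and close and dehydrate ring C to 15.

**Step 9.**
- What may go wrong: saturation of the C2=C3 bond of ring C if hydrogenation is prolonged, or slow cleavage if the catalyst is poisoned by traces of sulfur or phosphorus carried over from step 8.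
- Fallback: it sets out from 15 and ends at 16 without new intermediates. BCl3 with pentamethylbenzene as cation scavenger in CH2Cl2 at −78 °C cleaves benzyl ethers by a Lewis-acid ionisation pathway; at that temperature aryl methyl ethers should survive.

## Further compounds

F1 | step 7 | 1-[6-(allyloxy)-2,4-bis(benzyloxy)-3-methoxyphenyl]-3,3-dimethoxy-2-(2,3,4-trimethoxyphenyl)propan-1-one (racemic) | C=CCOc1cc(OCc2ccccc2)c(OC)c(OCc2ccccc2)c1C(=O)C(C(OC)OC)c1ccc(OC)c(OC)c1OC
F2 | step 7 | 1-[2,4-bis(benzyloxy)-6-hydroxy-3-methoxyphenyl]-3,3-dimethoxy-2-(2,3,4-trimethoxyphenyl)propan-1-one (racemic) | Oc1cc(OCc2ccccc2)c(OC)c(OCc2ccccc2)c1C(=O)C(C(OC)OC)c1ccc(OC)c(OC)c1OC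
F3 | step 1 | 1-[2,4,6-tris(benzyloxy)phenyl]ethanone | CC(=O)c1c(OCc2ccccc2)cc(OCc2ccccc2)cc1OCc1ccccc1
F4 | step 2 | 2-acetyl-3,5-bis(benzyloxy)-4,4-dimethoxycyclohexa-2,5-dien-1-one | CC(=O)C1=C(OCc2ccccc2)C(OC)(OC)C(OCc2ccccc2)=CC1=O
F5 | step 8 | (Z)-1-[2,4-bis(benzyloxy)-3-methoxy-6-[(E)-prop-1-en-1-yloxy]phenyl]-3-hydroxy-2-(2,3,4-trimethoxyphenyl)prop-2-en-1-one | C/C=C/Oc1cc(OCc2ccccc2)c(OC)c(OCc2ccccc2)c1C(=O)/C(=C\O)c1ccc(OC)c(OC)c1OC
F0 | step 9 | none | none
A1 | alternative 1 | 5,7-bis(benzyloxy)-3-(2-hydroxy-3,4-dimethoxyphenyl)-6-methoxychromen-4-one | COc1ccc(-c2coc3cc(OCc4ccccc4)c(OC)c(OCc4ccccc4)c3c2=O)c(O)c1OC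
A2 | alternative 1 | 5,7-bis(benzyloxy)-6-methoxy-3-[(E)-2-(tributylstannyl)ethenyl]chromen-4-one | CCCC[Sn](CCCC)(CCCC)/C=C/c1coc2cc(OCc3ccccc3)c(OC)c(OCc3ccccc3)c2c1=O
A3 | alternative 1 | 4-chloro-2,3-dimethoxycyclobut-2-en-1-one (racemic) | COC1=C(OC)C(Cl)C1=O
A4 | alternative 2 | 5,7-bis(benzyloxy)-6-methoxy-3-(2,3,4-trimethoxyphenyl)chromen-4-one (identical with 15) | COc1ccc(-c2coc3cc(OCc4ccccc4)c(OC)c(OCc4ccccc4)c3c2=O)c(OC)c1OC
A5 | alternative 2 | 5,7-bis(benzyloxy)-6-methoxy-2-(2,3,4-trimethoxyphenyl)chroman-4-one (racemic) | COc1ccc(C2CC(=O)c3c(OCc4ccccc4)c(OC)c(OCc4ccccc4)cc3O2)c(OC)c1OC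
A6 | alternative 3 | 5,7-bis(benzyloxy)-6-methoxy-3-(2,3,4-trimethoxyphenyl)-2-(trimethylsilyl)chromen-4-one | COc1ccc(-c2c([Si](C)(C)C)oc3cc(OCc4ccccc4)c(OC)c(OCc4ccccc4)c3c2=O)c(OC)c1OC
A7 | alternative 3 | 4,6-bis(benzyloxy)-2-hydroxy-5-methoxybenzaldehyde | O=Cc1c(O)cc(OCc2ccccc2)c(OC)c1OCc1ccccc1
A8 | alternative 3 | trimethyl[(2,3,4-trimethoxyphenyl)ethynyl]silane | COc1ccc(C#C[Si](C)(C)C)c(OC)c1OC
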